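The synthesis rests on disconnecting the O1–C7a aryl ether bond of the dihydrobenzofuran fused to ring A (the styryl-bearing resorcinol ring). Ring A carries oxygen at C6, so a chlorine at C7, where electrophilic chlorination ortho to that oxygen naturally places it, has a single ortho hydrogen, at C7a. Base therefore generates the C7=C7a aryne, and the C2 alkoxide closes the five-membered ring at C7a while the chlorine leaves without trace (cine substitution). The precursor is an open-chain (1S,2S)-1,2,2-triarylethanol, assembled by two ketone α-arylations and a dynamic kinetic transfer hydrogenation; the second dihydrobenzofuran arrives as an enantiopure aryl bromide made by rhodium carbene C–H insertion.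

Key step: step 15

Notation: benzofuran numbering (O1, C2, C3, C3a, C4–C7, C7a) is used for the dihydrobenzofuran fused to ring A; ring B is the benzo ring of the second dihydrobenzofuran; Bn = benzyl. ArA = 4-(benzyloxy)-5-chloro-2-[(E)-2-(4-(benzyloxy)phenyl)ethenyl]phenyl. ArB = (2R,3R)-7-(benzyloxy)-2-[4-(benzyloxy)phenyl]-3-[3,5-bis(benzyloxy)phenyl]-2,3-dihydro-1-benzofuran-5-yl.

Assumption: Rh2(R-PTAD)4 is taken as the catalyst antipode that sets the (3R) centre in step 6; should the sense of induction be the opposite, Rh2(S-PTAD)4 is used instead, with nothing else changed.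

**Route**

Step 1
Reactants: 1 5-bromo-2,3-dihydroxybenzaldehyde
Product: 2 3-(benzyloxy)-5-bromo-2-hydroxybenzaldehyde
Conditions: NaH (2.2 equiv), DMF, 0 °C → rt; BnBr (1.0 equiv); aq. HCl work-up
Reagents that add atoms: benzyl bromide, BrCc1ccccc1
Why: Williamson etherification of the dianion, which should react at the 3-phenoxide because the 2-phenoxide is delocalised into and chelated by the ortho formyl group.

Step 2
Reactants: 2 3-(benzyloxy)-5-bromo-2-hydroxybenzaldehyde; 3 4-(benzyloxy)benzyl chloride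
Product: 4 3-(benzyloxy)-2-{[4-(benzyloxy)phenyl]methoxy}-5-bromobenzaldehyde
Conditions: K2CO3, NaI (cat.), DMF, 60 °C
Reagents that add atoms: none
Why: Williamson etherification of the one remaining phenol with a reactive benzylic chloride.

Step 3
Reactants: 4 3-(benzyloxy)-2-{[4-(benzyloxy)phenyl]methoxy}-5-bromobenzaldehyde; 5 1,3-bis(benzyloxy)-5-bromobenzene
Product: 7 racemic diarylmethanol, via aryl Grignard reagent 6 (not isolated)
Conditions: 5, Mg, THF, 50 °C; then 4, THF, 0 °C; aq. NH4Cl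
Reagents that add atoms: none
Why: Grignard 1,2-addition to the aldehyde, with the aryl bromide of 4 inert at 0 °C; the carbinol centre is formed racemic and is removed in step 4.

Step 4
Reactants: 7 racemic diarylmethanol
Product: 8 [3-(benzyloxy)-2-{[4-(benzyloxy)phenyl]methoxy}-5-bromophenyl][3,5-bis(benzyloxy)phenyl]methanone
Conditions: activated MnO2 (excess), CH2Cl2, rt
Reagents that add atoms: none
Why: MnO2 oxidation of a doubly benzylic alcohol to the benzophenone; ethers and the aryl bromide are untouched.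

Step 5
Reactants: 8 diaryl ketone
Product: 9 hydrazone of 8 (E/Z mixture)
Conditions: N2H4·H2O (excess), AcOH (cat.), EtOH, 80 °C
Reagents that add atoms: hydrazine (used as the hydrate), NN
Why: Acid-catalysed hydrazone condensation, driven by excess hydrazine because the ketone is hindered by its ortho alkoxy group.

Step 6
Reactants: 9 hydrazone of 8
Product: 11 (2S,3R)-7-(benzyloxy)-2-[4-(benzyloxy)phenyl]-3-[3,5-bis(benzyloxy)phenyl]-5-bromo-2,3-dihydro-1-benzofuran (2,3-cis), via diaryldiazomethane 10 (not isolated)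
Conditions: MnO2, CH2Cl2, 0 °C; then Rh2(R-PTAD)4 (1 mol %), 0 °C → rt
Reagents that add atoms: none
Why: MnO2 dehydrogenates the hydrazone to the diaryldiazomethane, whose rhodium carbene inserts into the adjacent benzylic ether C–H bond (intramolecular 1,5 C–H insertion of a donor/donor carbene); the chiral carboxylate catalyst should set C3 as (R), and the 2,3-cis relationship is the usual kinetic outcome of this insertion.

Step 7
Reactants: 11 cis-dihydrobenzofuran bromide
Product: 12 (2R,3R)-7-(benzyloxy)-2-[4-(benzyloxy)phenyl]-3-[3,5-bis(benzyloxy)phenyl]-5-bromo-2,3-dihydro-1-benzofuran (2,3-trans; ArB–Br)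
Conditions: CF3CO2H, CH2Cl2, 0 °C → rt
Reagents that add atoms: none
Why: Acid-mediated epimerisation of a 2-aryl-2,3-dihydrobenzofuran: reversible ionisation of the O1–C2 bond to the 4-(benzyloxy)benzyl cation and reclosure under thermodynamic control should give the 2,3-trans ring, with C3 untouched and C2 becoming (R).

Step 8
Reactants: 13 2-bromo-5-hydroxybenzaldehyde
Product: 14 2-bromo-4-chloro-5-hydroxybenzaldehyde
Conditions: N-chlorosuccinimide, TsOH·H2O (cat.), MeCN, rt → 50 °C
Reagents that add atoms: N-chlorosuccinimide, ClN1C(=O)CCC1=O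
Why: Electrophilic aromatic chlorination ortho to the phenol, expected at C4 (the ortho site not flanked by the formyl group) by analogy with the dibromination of 3-hydroxybenzaldehyde, which places its second halogen there.

Step 9
Reactants: 14 2-bromo-4-chloro-5-hydroxybenzaldehyde
Product: 15 5-(benzyloxy)-2-bromo-4-chlorobenzaldehyde
Conditions: BnBr, K2CO3, DMF, rt
Reagents that add atoms: benzyl bromide, BrCc1ccccc1
Why: Williamson etherification of the phenol.

Step 10
Reactants: 3 4-(benzyloxy)benzyl chloride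
Product: 16 diethyl {[4-(benzyloxy)phenyl]methyl}phosphonate
Conditions: P(OEt)3 (neat), 150 °C
Reagents that add atoms: triethyl phosphite, CCOP(OCC)OCC
Why: Michaelis–Arbuzov reaction of a benzylic chloride.

Step 11
Reactants: 15 5-(benzyloxy)-2-bromo-4-chlorobenzaldehyde; 16 diethyl {[4-(benzyloxy)phenyl]methyl}phosphonate
Product: 17 1-(benzyloxy)-5-{(E)-2-[4-(benzyloxy)phenyl]ethenyl}-4-bromo-2-chlorobenzene (ArA–Br)
Conditions: KOtBu, THF, 0 °C → rt
Reagents that add atoms: none
Why: Horner–Wadsworth–Emmons olefination with a benzylic phosphonate, which should give the (E)-stilbene.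

Step 12
Reactants: 17 ArA–Br; 18 1-[4-(benzyloxy)phenyl]ethan-1-one
Product: 19 1-[4-(benzyloxy)phenyl]-2-ArA-ethan-1-one
Conditions: Pd2(dba)3 (2 mol %), Xantphos (5 mol %), NaOtBu, toluene, 80 °C
Reagents that add atoms: none
Why: Palladium-catalysed ketone α-arylation; the Xantphos catalyst should insert into the C–Br bond only, leaving the electron-rich C–Cl bond, and the ortho styryl group disfavours a second arylation.

Step 13
Reactants: 19 1-[4-(benzyloxy)phenyl]-2-ArA-ethan-1-one; 12 ArB–Br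
Product: 20 1-[4-(benzyloxy)phenyl]-2-ArA-2-ArB-ethan-1-one (mixture of epimers at C2 of the ethanone)
Conditions: Pd2(dba)3 (3 mol %), Xantphos (7 mol %), NaOtBu, toluene, 100 °C
Reagents that add atoms: none
Why: Palladium-catalysed α-arylation of the more acidic benzylic ketone with an unhindered aryl bromide; the new centre is configurationally labile, so an epimer mixture is expected and is acceptable.

Step 14
Reactants: 20 1-[4-(benzyloxy)phenyl]-2-ArA-2-ArB-ethan-1-one
Product: 21 (1S,2S)-1-[4-(benzyloxy)phenyl]-2-ArA-2-ArB-ethan-1-ol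
Conditions: RuCl[(S,S)-TsDPEN](p-cymene) (5 mol %), HCO2H/Et3N (5:2), DMF, 40 °C
Reagents that add atoms: none
Why: Noyori–Ikariya asymmetric transfer hydrogenation under dynamic kinetic resolution: the α-hydrogen, flanked by the carbonyl and two aryl rings, is acidic enough for the epimers of 20 to interconvert in the medium, the (S,S)-catalyst should give the (S)-carbinol as with other aryl ketones, and the epimer that can hold the bulky ortho-substituted ring-A aryl anti to the incoming hydride (Felkin–Anh) should be reduced faster, which sets the (S) diarylmethine centre.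

Step 15
Reactants: 21 (1S,2S)-1-[4-(benzyloxy)phenyl]-2-ArA-2-ArB-ethan-1-ol
Product: 23 heptabenzyl ether of the target, via aryne lithium alkoxide 22 (not isolated)
Conditions: LiTMP (3 equiv, from 2,2,6,6-tetramethylpiperidine and n-BuLi), THF, −78 → 0 °C; aq. NH4Cl
Reagents that add atoms: none
Why: LiTMP first forms the C2 lithium alkoxide and then removes the only hydrogen ortho to chlorine (C7a–H; the other ortho position, C6, carries the benzyloxy group), and loss of LiCl gives the C7=C7a aryne 22. The alkoxide adds to C7a in a 5-exo-dig closure of the O1–C2–C3–C3a–C7a ring, and the C7 aryllithium, flanked by two oxygens, is protonated by tetramethylpiperidine or on quench, so that chlorine is replaced by hydrogen (cine substitution). The closest known reaction is the classical ring closure through arynes of 2-(3-halophenyl)ethanols to 2,3-dihydrobenzofurans. No stereocentre is created: C2 and C3 are carried over from 21 (the adjacent alkoxide disfavours deprotonation at C3), so the Felkin alcohol gives the 2,3-trans ring. Site selectivity is secured by the tether, which can reach only C7a (attack at C7 would need a meta-bridged ring), and by the C6 oxygen, which stabilises negative charge at C7; the hindered, non-nucleophilic amide is chosen so that it should neither add to the aryne nor attack the benzyl ethers at low temperature.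

Step 16
Reactants: 23 heptabenzyl ether of the target
Product: 24 target, (2S,3S)-3-[(2R,3R)-3-(3,5-dihydroxyphenyl)-7-hydroxy-2-(4-hydroxyphenyl)-2,3-dihydro-1-benzofuran-5-yl]-2-(4-hydroxyphenyl)-4-[(E)-2-(4-hydroxyphenyl)ethenyl]-2,3-dihydro-1-benzofuran-6-ol
Conditions: BCl3 (excess), pentamethylbenzene (excess), CH2Cl2, −78 °C; MeOH quench
Reagents that add atoms: none
Why: Lewis-acid cleavage of aryl benzyl ethers with a non-basic cation scavenger, which should spare the stilbene; any reversible opening of the two O1–C2 bonds should reclose to the more stable 2,3-trans rings.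

**Compound list**

1 | 5-bromo-2,3-dihydroxybenzaldehyde | O=Cc1cc(Br)cc(O)c1O | starting material
2 | 3-(benzyloxy)-5-bromo-2-hydroxybenzaldehyde | O=Cc1cc(Br)cc(OCc2ccccc2)c1O | intermediate
3 | 1-(benzyloxy)-4-(chloromethyl)benzene [4-(benzyloxy)benzyl chloride] | ClCc1ccc(OCc2ccccc2)cc1 | starting material
4 | 3-(benzyloxy)-2-{[4-(benzyloxy)phenyl]methoxy}-5-bromobenzaldehyde | O=Cc1cc(Br)cc(OCc2ccccc2)c1OCc1ccc(OCc2ccccc2)cc1 | intermediate
5 | 1,3-bis(benzyloxy)-5-bromobenzene | Brc1cc(OCc2ccccc2)cc(OCc2ccccc2)c1 | starting material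
6 | [3,5-bis(benzyloxy)phenyl]magnesium bromide | Br[Mg]c1cc(OCc2ccccc2)cc(OCc2ccccc2)c1 | intermediate
7 | rac-[3-(benzyloxy)-2-{[4-(benzyloxy)phenyl]methoxy}-5-bromophenyl][3,5-bis(benzyloxy)phenyl]methanol | OC(c1cc(OCc2ccccc2)cc(OCc2ccccc2)c1)c1cc(Br)cc(OCc2ccccc2)c1OCc1ccc(OCc2ccccc2)cc1 | intermediate
8 | [3-(benzyloxy)-2-{[4-(benzyloxy)phenyl]methoxy}-5-bromophenyl][3,5-bis(benzyloxy)phenyl]methanone | O=C(c1cc(OCc2ccccc2)cc(OCc2ccccc2)c1)c1cc(Br)cc(OCc2ccccc2)c1OCc1ccc(OCc2ccccc2)cc1 | intermediate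
9 | hydrazone of 8 (E/Z mixture) | NN=C(c1cc(OCc2ccccc2)cc(OCc2ccccc2)c1)c1cc(Br)cc(OCc2ccccc2)c1OCc1ccc(OCc2ccccc2)cc1 | intermediate
10 | 1-(benzyloxy)-2-{[4-(benzyloxy)phenyl]methoxy}-5-bromo-3-{[3,5-bis(benzyloxy)phenyl](diazo)methyl}benzene | [N-]=[N+]=C(c1cc(OCc2ccccc2)cc(OCc2ccccc2)c1)c1cc(Br)cc(OCc2ccccc2)c1OCc1ccc(OCc2ccccc2)cc1 | intermediate
11 | (2S,3R)-7-(benzyloxy)-2-[4-(benzyloxy)phenyl]-3-[3,5-bis(benzyloxy)phenyl]-5-bromo-2,3-dihydro-1-benzofuran (2,3-cis) | Brc1cc(OCc5ccccc5)c2c(c1)[C@@H](c1cc(OCc5ccccc5)cc(OCc5ccccc5)c1)[C@@H](c1ccc(OCc5ccccc5)cc1)O2 | intermediate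
12 | (2R,3R)-7-(benzyloxy)-2-[4-(benzyloxy)phenyl]-3-[3,5-bis(benzyloxy)phenyl]-5-bromo-2,3-dihydro-1-benzofuran (2,3-trans; ArB–Br) | Brc1cc(OCc5ccccc5)c2c(c1)[C@@H](c1cc(OCc5ccccc5)cc(OCc5ccccc5)c1)[C@H](c1ccc(OCc5ccccc5)cc1)O2 | intermediate
13 | 2-bromo-5-hydroxybenzaldehyde | O=Cc1cc(O)ccc1Br | starting material
14 | 2-bromo-4-chloro-5-hydroxybenzaldehyde | O=Cc1cc(O)c(Cl)cc1Br | intermediate
15 | 5-(benzyloxy)-2-bromo-4-chlorobenzaldehyde | O=Cc1cc(OCc2ccccc2)c(Cl)cc1Br | intermediate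
16 | diethyl {[4-(benzyloxy)phenyl]methyl}phosphonate | CCOP(=O)(OCC)Cc1ccc(OCc2ccccc2)cc1 | intermediate
17 | 1-(benzyloxy)-5-{(E)-2-[4-(benzyloxy)phenyl]ethenyl}-4-bromo-2-chlorobenzene (ArA–Br) | Brc1cc(Cl)c(OCc2ccccc2)cc1/C=C/c1ccc(OCc2ccccc2)cc1 | intermediate
18 | 1-[4-(benzyloxy)phenyl]ethan-1-one | CC(=O)c1ccc(OCc2ccccc2)cc1 | starting material
19 | 1-[4-(benzyloxy)phenyl]-2-{4-(benzyloxy)-2-[(E)-2-(4-(benzyloxy)phenyl)ethenyl]-5-chlorophenyl}ethan-1-one | c1ccccc1COc1ccc(/C=C/c2cc(OCc5ccccc5)c(Cl)cc2CC(=O)c2ccc(OCc5ccccc5)cc2)cc1 | intermediate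
20 | 1-[4-(benzyloxy)phenyl]-2-{4-(benzyloxy)-2-[(E)-2-(4-(benzyloxy)phenyl)ethenyl]-5-chlorophenyl}-2-{(2R,3R)-7-(benzyloxy)-2-[4-(benzyloxy)phenyl]-3-[3,5-bis(benzyloxy)phenyl]-2,3-dihydro-1-benzofuran-5-yl}ethan-1-one, mixture of epimers at C2 of the ethanone | c1ccccc1COc1ccc(/C=C/c2cc(OCc5ccccc5)c(Cl)cc2C(c2cc(OCc5ccccc5)c4c(c2)[C@@H](c2cc(OCc5ccccc5)cc(OCc5ccccc5)c2)[C@H](c2ccc(OCc5ccccc5)cc2)O4)C(=O)c2ccc(OCc5ccccc5)cc2)cc1 | intermediate
21 | (1S,2S)-1-[4-(benzyloxy)phenyl]-2-{4-(benzyloxy)-2-[(E)-2-(4-(benzyloxy)phenyl)ethenyl]-5-chlorophenyl}-2-{(2R,3R)-7-(benzyloxy)-2-[4-(benzyloxy)phenyl]-3-[3,5-bis(benzyloxy)phenyl]-2,3-dihydro-1-benzofuran-5-yl}ethan-1-ol | c1ccccc1COc1ccc(/C=C/c2cc(OCc5ccccc5)c(Cl)cc2[C@H](c2cc(OCc5ccccc5)c4c(c2)[C@@H](c2cc(OCc5ccccc5)cc(OCc5ccccc5)c2)[C@H](c2ccc(OCc5ccccc5)cc2)O4)[C@@H](c2ccc(OCc5ccccc5)cc2)O)cc1 | intermediate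
22 | lithium alkoxide of 21 in which the C–Cl carbon and its ortho CH form an aryne (5,6-didehydro ring A; C7=C7a in benzofuran numbering) | c1ccccc1COc1ccc(/C=C/C2=C([C@H](c3cc(OCc5ccccc5)c4c(c3)[C@@H](c3cc(OCc5ccccc5)cc(OCc5ccccc5)c3)[C@H](c3ccc(OCc5ccccc5)cc3)O4)[C@@H](c3ccc(OCc5ccccc5)cc3)[O-])C#CC(OCc5ccccc5)=C2)cc1.[Li+] | intermediate
23 | (2S,3S)-6-(benzyloxy)-2-[4-(benzyloxy)phenyl]-4-{(E)-2-[4-(benzyloxy)phenyl]ethenyl}-3-{(2R,3R)-7-(benzyloxy)-2-[4-(benzyloxy)phenyl]-3-[3,5-bis(benzyloxy)phenyl]-2,3-dihydro-1-benzofuran-5-yl}-2,3-dihydro-1-benzofuran | c1ccccc1COc1ccc(/C=C/c2cc(OCc5ccccc5)cc3c2[C@H](c2cc(OCc5ccccc5)c4c(c2)[C@@H](c2cc(OCc5ccccc5)cc(OCc5ccccc5)c2)[C@H](c2ccc(OCc5ccccc5)cc2)O4)[C@@H](c2ccc(OCc5ccccc5)cc2)O3)cc1 | intermediate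
24 | (2S,3S)-3-[(2R,3R)-3-(3,5-dihydroxyphenyl)-7-hydroxy-2-(4-hydroxyphenyl)-2,3-dihydro-1-benzofuran-5-yl]-2-(4-hydroxyphenyl)-4-[(E)-2-(4-hydroxyphenyl)ethenyl]-2,3-dihydro-1-benzofuran-6-ol | Oc1ccc(/C=C/c2cc(O)cc3c2[C@H](c2cc(O)c4c(c2)[C@@H](c2cc(O)cc(O)c2)[C@H](c2ccc(O)cc2)O4)[C@@H](c2ccc(O)cc2)O3)cc1 | target

**Step count and risks**

Total step count: 16. Longest linear sequence: 11 steps (steps 1–7, then 13–16, from compound 1).

Steps most likely to fail:

1. Step 15 (key step). Metalation next to chlorine may be slower than deprotonation elsewhere: at benzylic ether CH2 groups (leading to Wittig rearrangement), or at the diarylmethine hydrogen of the ring-B dihydrobenzofuran (leading to β-elimination of its aryloxide). The amide may also add to the aryne. Fallback: setting out from 21, zincation at the same carbon with LiTMP in the presence of ZnCl2·2LiCl (THF, −78 °C; the arylzinc does not lose chloride) followed by I2 should give the aryl iodide F1. CuI/1,10-phenanthroline/Cs2CO3 in toluene at 110 °C (intramolecular Ullmann etherification) then closes the same O1–C7a bond to the 7-chloro dihydrobenzofuran F2. Hydrodechlorination (Pd(OAc)2, XPhos, HCO2Na, DMF, 80 °C) comes back to the route at 23.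

2. Step 14. Hydride transfer to the congested ketone may be slow, or the catalyst may discriminate poorly between the interconverting epimers, so that the diastereoselectivity is low. Fallback: setting out from 20, substrate-controlled Luche reduction (NaBH4, CeCl3·7H2O, MeOH/THF, −40 °C) should give the two Felkin alcohols, 21 and the (1R,2R) alcohol F3. These are diastereomers because ArB is enantiopure, and they are separated by preparative HPLC. F3 is recycled to 20 by Dess–Martin oxidation, and the fallback comes back to the route at 21.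

3. Step 16. The Lewis acid may ionise the O1–C2 bonds of both dihydrobenzofurans with irreversible capture of the benzylic cations (by the scavenger, chloride or the stilbene) instead of reclosure, or cleavage of the seven ethers may stay incomplete. Fallback: setting out from 23, silane transfer hydrogenolysis under neutral conditions that leave alkenes alone (Pd(OAc)2, Et3SiH, Et3N, CH2Cl2, rt) should give the heptakis(triethylsilyl) ether F4. Desilylation with Bu4NF/AcOH in THF at 0 °C comes back to the route at 24.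

Further compounds
F1 | step 15 | (1S,2S)-1-[4-(benzyloxy)phenyl]-2-{4-(benzyloxy)-5-chloro-6-iodo-2-[(E)-2-(4-(benzyloxy)phenyl)ethenyl]phenyl}-2-ArB-ethan-1-ol | c1ccccc1COc1ccc(/C=C/c2cc(OCc5ccccc5)c(Cl)c(I)c2[C@H](c2cc(OCc5ccccc5)c4c(c2)[C@@H](c2cc(OCc5ccccc5)cc(OCc5ccccc5)c2)[C@H](c2ccc(OCc5ccccc5)cc2)O4)[C@@H](c2ccc(OCc5ccccc5)cc2)O)cc1
F2 | step 15 | 7-chloro derivative of 23, (2S,3S)-6-(benzyloxy)-7-chloro-2-[4-(benzyloxy)phenyl]-4-{(E)-2-[4-(benzyloxy)phenyl]ethenyl}-3-ArB-2,3-dihydro-1-benzofuran | c1ccccc1COc1ccc(/C=C/c2cc(OCc5ccccc5)c(Cl)c3c2[C@H](c2cc(OCc5ccccc5)c4c(c2)[C@@H](c2cc(OCc5ccccc5)cc(OCc5ccccc5)c2)[C@H](c2ccc(OCc5ccccc5)cc2)O4)[C@@H](c2ccc(OCc5ccccc5)cc2)O3)cc1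
F3 | step 14 | (1R,2R)-1-[4-(benzyloxy)phenyl]-2-ArA-2-ArB-ethan-1-ol | c1ccccc1COc1ccc(/C=C/c2cc(OCc5ccccc5)c(Cl)cc2[C@@H](c2cc(OCc5ccccc5)c4c(c2)[C@@H](c2cc(OCc5ccccc5)cc(OCc5ccccc5)c2)[C@H](c2ccc(OCc5ccccc5)cc2)O4)[C@H](c2ccc(OCc5ccccc5)cc2)O)cc1
F4 | step 16 | heptakis(triethylsilyl) ether of 24 | CC[Si](CC)(CC)Oc1ccc(/C=C/c2cc(O[Si](CC)(CC)CC)cc3c2[C@H](c2cc(O[Si](CC)(CC)CC)c4c(c2)[C@@H](c2cc(O[Si](CC)(CC)CC)cc(O[Si](CC)(CC)CC)c2)[C@H](c2ccc(O[Si](CC)(CC)CC)cc2)O4)[C@@H](c2ccc(O[Si](CC)(CC)CC)cc2)O3)cc1
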